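Follow one molecule. A substrate molecule reaches a fork, where I take it that the second nucleophile sends it to the other capture product and dissolved gas sends it to the target.

| flask | substrate | second nucleophile | gas | remark | time |
|---|---|---|---|---|---|
| west | 0.50 mM | 0.525 mM | 0.28 mM (held) | the very flask that is asked about, followed so far |  |
| south-east | 0.34 mM | 0.525 mM | 0.28 mM (held) | run made earlier |  |
| flask | 0.50 mM | 0.525 mM | 0.28 mM (held) |  | 12 min |

| run | time / min | target / % | other capture product / % |
|---|---|---|---|
| west | 0.200 | 8.5 | 73.1 |
| west | 0.333 | 8.9 | 77.6 |
| west | 0.417 | 10.9 | 77.7 |
| west | 0.667 | 9.8 | 77.8 |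
| west | 1.00 | 10.8 | 77.4 |
| west | 1.50 | 10.5 | 78.4 |
| west | 2.50 | 10.2 | 78.1 |
| south-east | 1.33 | 7.8 | 81.6 |
| south-east | 2.50 | 8.0 | 81.8 |
| south-east | 4.00 | 6.8 | 81.2 |
| south-east | 5.00 | 8.5 | 82.7 |
| south-east | 6.00 | 7.9 | 82.4 |
| south-east | 8.00 | 7.6 | 82.9 |

(scatter of a reading: 0.5 percentage points)

- at the start none of the gas is in solution

1. ratio of target to other capture product at 0.30 s
2. ratio of target to other capture product at 15 s
3. ratio of target to other capture product at 12 min
4. which of target and other capture product there is more of at 12 min

With dissolved gas steady, the odds of target against other capture product at the fork are a / c(second nucleophile). Each other capture product uses up one second nucleophile, so summing the odds over a run gives: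

target = a · ln(c(second nucleophile) charged / c(second nucleophile) left)

West, last reading: other capture product 0.390 mM, logarithm 1.36, a = 0.0374 mM.

South-east, last reading: other capture product 0.282 mM, logarithm 0.770, a = 0.0336 mM.

Their mean is the tie level, read from these two readings, the concentration of second nucleophile at which target and other capture product form with equal odds: 0.0355 mM. It is a selectivity factor times the dissolved gas that a molecule at the fork meets on average over a run.

This flask repeats the west run, so at 12 min I expect a ratio of 0.124, with the other capture product ahead, and about the same at 15 s.

The weak link is 0.30 s, when dissolved gas has barely begun. If the other capture product follows the loss of substrate, the west run's first reading, 73.1% against a late 78.1%, reads as a substrate time of: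

τ = 4.37 s

The gas uptake time is unread, so I guess it equals τ. On that guess a molecule at the fork meets on average half of saturation over the run, but 3.43% of saturation over the first 0.30 s:

ratio at 0.30 s = (tie level / c(second nucleophile)) · (0.30 s / τ) = 0.00465

The forecast gives 2, 0.133 and 0.131, with other capture product ahead. It pairs the species the other way round from me: “the gas forms the other capture product and the nucleophile forms the target”.

The flask gives 0.00557, 0.122 and 0.130, with other capture product ahead, at 77.9% against 10.1% of target.

    second nucleophile + intermediate → other capture product (k = 45000 L mol⁻¹ s⁻¹)
    substrate → intermediate (k = 0.230 s⁻¹)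
    first nucleophile + intermediate → target (k = 9840 L mol⁻¹ s⁻¹)
    gas ⇌ first nucleophile, rate k4*(csat - [first nucleophile]) (kL = 0.290 s⁻¹)
    intermediate → solvolysis product (k = 1.84 s⁻¹)
    intermediate → side product (k = 0.153 s⁻¹)

In these equations the first nucleophile is what I called dissolved gas, and the second nucleophile makes the other capture product. With this flask's 77.9% of other capture product, the tie level gives 9.62% of target. A neighbouring flask charged with 0.20 mM of substrate ends with 84.6% of other capture product, and the same reckoning gives 6.90% of target there. That neighbouring flask holds 6.82% of target, a ratio of 0.0807.

The numbers in the tables were generated by integration on assumed constants; the scatter is artificial.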